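The plan rests on cutting the benzylic C2–O1 bond of the 1,4-dioxane ring. C2 sits para to the free phenol of the syringyl ring, so it is a latent p-quinone methide carbon, as in the presumed biosynthesis. The precursor is an eight-membered benzo-fused cyclic carbonate. In it a C(=O)–O unit is inserted between O1 and C2, and the syringyl phenol is silylated. Fluoride then does everything in one operation: desilylation, 1,6-elimination to the quinone methide, loss of CO2, and closure of O1 on C2. This contracts the ring from eight to six atoms and sets C2 trans to the lactate-derived C3 methyl stereocentre.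

Key step: step 7

Assumption: compounds 1, 3 and 7 are taken as catalogue chemicals; the carbinol epimers formed in step 5 are carried on together, and the SMILES of 11–14 show the expected major one, because this carbon is planarised in step 7.

Step 1
Reactants: 1 4-bromo-2,6-dimethoxyphenol
Product: 2 (4-bromo-2,6-dimethoxyphenoxy)(tert-butyl)dimethylsilane
Conditions: TBSCl, imidazole, DMF, rt
Reagents that add atoms: tert-butyldimethylsilyl chloride, CC(C)(C)[Si](C)(C)Cl
Why: Standard imidazole-promoted O-silylation of a phenol, which masks the acidic OH for the lithiation and installs the fluoride trigger used in step 7.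

Step 2
Reactants: 2 (4-bromo-2,6-dimethoxyphenoxy)(tert-butyl)dimethylsilane; 3 (S)-2-hydroxy-N,N-dimethylpropanamide
Product: 6 (S)-1-[4-(tert-butyldimethylsilyloxy)-3,5-dimethoxyphenyl]-2-hydroxypropan-1-one, via aryllithium 4 (not isolated), via chloromagnesium alkoxide 5 (not isolated)
Conditions: 2, n-BuLi, THF, −78 °C; separately 3, i-PrMgCl, THF, −20 °C; combine, −78 → 0 °C; then cold 1 M HCl
Reagents that add atoms: none
Why: Bromine–lithium exchange followed by acylation of the aryllithium with a tertiary amide (Weinreb-type ketone synthesis), in which the pre-formed alkoxide shields the OH and chelation should prevent over-addition and enolisation, so the (S) centre of the lactic acid unit is carried over unchanged.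

Step 3
Reactants: 6 (S)-1-[4-(tert-butyldimethylsilyloxy)-3,5-dimethoxyphenyl]-2-hydroxypropan-1-one; 7 5-allyl-2-hydroxy-3-methoxybenzaldehyde
Product: 8 5-allyl-2-{[(R)-1-[4-(tert-butyldimethylsilyloxy)-3,5-dimethoxyphenyl]-1-oxopropan-2-yl]oxy}-3-methoxybenzaldehyde
Conditions: PPh3, DIAD, THF, 0 °C → rt
Reagents that add atoms: none
Why: Mitsunobu etherification, in which the acidic salicylaldehyde-type phenol displaces the activated α-keto carbinol by SN2 with inversion, turning the (S) alcohol into the (R) aryl ether carbon that becomes C3 of the target.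

Step 4
Reactants: 8 5-allyl-2-{[(R)-1-[4-(tert-butyldimethylsilyloxy)-3,5-dimethoxyphenyl]-1-oxopropan-2-yl]oxy}-3-methoxybenzaldehyde
Product: 10 (R)-2-(4-allyl-2-hydroxy-6-methoxyphenoxy)-1-[4-(tert-butyldimethylsilyloxy)-3,5-dimethoxyphenyl]propan-1-one, via aryl formate 9 (not isolated)
Conditions: 30% H2O2, H2SO4 (cat.), MeOH, rt
Reagents that add atoms: hydrogen peroxide, OO
Why: Acid-catalysed Dakin-type (Baeyer–Villiger) oxidation of an o-alkoxybenzaldehyde, in which the electron-rich aryl group migrates to oxygen and the formate is methanolysed in situ, while H2O2/H+ should leave the terminal alkene, the aryl ketone and the aryl silyl ether untouched.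

Step 5
Reactants: 10 (R)-2-(4-allyl-2-hydroxy-6-methoxyphenoxy)-1-[4-(tert-butyldimethylsilyloxy)-3,5-dimethoxyphenyl]propan-1-one
Product: 11 (1S,2R)-2-(4-allyl-2-hydroxy-6-methoxyphenoxy)-1-[4-(tert-butyldimethylsilyloxy)-3,5-dimethoxyphenyl]propan-1-ol
Conditions: NaBH4, THF/MeOH, 0 °C
Reagents that add atoms: none
Why: Borohydride reduction of the aryl ketone, where cation-chelated (Cram chelate) hydride delivery should favour the erythro (1S,2R) alcohol, although the carbinol configuration is immaterial because this carbon is planarised in step 7.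

Step 6
Reactants: 11 (1S,2R)-2-(4-allyl-2-hydroxy-6-methoxyphenoxy)-1-[4-(tert-butyldimethylsilyloxy)-3,5-dimethoxyphenyl]propan-1-ol
Product: 13 (4S,5R)-9-allyl-4-[4-(tert-butyldimethylsilyloxy)-3,5-dimethoxyphenyl]-7-methoxy-5-methyl-4,5-dihydro-2H-1,3,6-benzotrioxocin-2-one, via mixed pentafluorophenyl carbonate 12 (not isolated)
Conditions: (C6F5O)2CO, i-Pr2NEt, DMAP (cat.), THF, slow addition, 2 mM, 0 °C → rt
Reagents that add atoms: bis(pentafluorophenyl) carbonate, O=C(Oc1c(F)c(F)c(F)c(F)c1F)Oc1c(F)c(F)c(F)c(F)c1F
Why: Cyclic carbonate formation from a diol and an activated carbonate, as used for eight-membered cyclic carbonate monomers: the phenol is acylated first and the secondary alcohol then displaces pentafluorophenoxide under high dilution, helped by the rigid catechol diether backbone and by the absence of acid or chloride that could ionise the benzylic position.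

Step 7
Reactants: 13 (4S,5R)-9-allyl-4-[4-(tert-butyldimethylsilyloxy)-3,5-dimethoxyphenyl]-7-methoxy-5-methyl-4,5-dihydro-2H-1,3,6-benzotrioxocin-2-one
Product: 17 4-[(2R,3R)-7-allyl-5-methoxy-3-methyl-2,3-dihydro-1,4-benzodioxin-2-yl]-2,6-dimethoxyphenol, via ring phenoxide 14 (not isolated), via quinone methide carbonate anion 15 (not isolated), via quinone methide phenoxide 16 (not isolated)
Conditions: CsF, MeCN/DMF, 4 Å MS, 5 mM, 0 °C → rt; then AcOH
Reagents that add atoms: none
Why: Proposed new method: fluoride cleaves the aryl silyl ether and phenoxide 14 expels the benzylic carbonate oxygen by 1,6-elimination, opening the eight-membered ring to p-quinone methide 15, whose aryl hemicarbonate anion loses CO2 to give phenoxide 16 that is still tied to the methyl-bearing carbon through the ether oxygen. This phenoxide oxygen adds to the quinone methide carbon in a 6-exo-trig oxa-1,6-conjugate addition, so the C(=O)–O unit is extruded, the 1,4-dioxane ring is closed and the syringyl ring is rearomatised. The closest known reaction types are the self-immolative 1,6-elimination of 4-hydroxybenzyl carbonates, the decarboxylative etherification of aryl benzyl carbonates and the quinone methide closure assumed in the biosynthesis of benzodioxane neolignans; their union as a ring contraction of a cyclic carbonate is the new element. The new stereocentre C2 is controlled by the fixed (R) centre C3: a chair-like transition state with aryl and methyl groups pseudo-equatorial should give the trans (2R,3R) ring, and because the addition is reversible through the free phenoxide any cis isomer should drain to the diequatorial trans isomer. Regioselectivity is built into the substrate, since only the oxygen released from the carbonate (meta to the allyl group) can reach the quinone methide carbon. The step needs ring closure to outrun water capture and tautomerisation of the quinone methide to the enol ether, which the intramolecular six-membered path under dry and dilute conditions should secure.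

Compound list
1 | 4-bromo-2,6-dimethoxyphenol | COc1cc(Br)cc(OC)c1O | starting material
2 | (4-bromo-2,6-dimethoxyphenoxy)(tert-butyl)dimethylsilane | COc1cc(Br)cc(OC)c1O[Si](C)(C)C(C)(C)C | intermediate
3 | (S)-2-hydroxy-N,N-dimethylpropanamide | C[C@H](O)C(=O)N(C)C | starting material
4 | [4-(tert-butyldimethylsilyloxy)-3,5-dimethoxyphenyl]lithium | [Li]c1cc(OC)c(O[Si](C)(C)C(C)(C)C)c(OC)c1 | intermediate
5 | chloromagnesium alkoxide of (S)-2-hydroxy-N,N-dimethylpropanamide | C[C@H](O[Mg]Cl)C(=O)N(C)C | intermediate
6 | (S)-1-[4-(tert-butyldimethylsilyloxy)-3,5-dimethoxyphenyl]-2-hydroxypropan-1-one | C[C@H](O)C(=O)c1cc(OC)c(O[Si](C)(C)C(C)(C)C)c(OC)c1 | intermediate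
7 | 5-allyl-2-hydroxy-3-methoxybenzaldehyde | C=CCc1cc(C=O)c(O)c(OC)c1 | starting material
8 | 5-allyl-2-{[(R)-1-[4-(tert-butyldimethylsilyloxy)-3,5-dimethoxyphenyl]-1-oxopropan-2-yl]oxy}-3-methoxybenzaldehyde | C[C@@H](Oc1c(C=O)cc(CC=C)cc1OC)C(=O)c1cc(OC)c(O[Si](C)(C)C(C)(C)C)c(OC)c1 | intermediate
9 | 5-allyl-2-{[(R)-1-[4-(tert-butyldimethylsilyloxy)-3,5-dimethoxyphenyl]-1-oxopropan-2-yl]oxy}-3-methoxyphenyl formate | C[C@@H](Oc1c(OC=O)cc(CC=C)cc1OC)C(=O)c1cc(OC)c(O[Si](C)(C)C(C)(C)C)c(OC)c1 | intermediate
10 | (R)-2-(4-allyl-2-hydroxy-6-methoxyphenoxy)-1-[4-(tert-butyldimethylsilyloxy)-3,5-dimethoxyphenyl]propan-1-one | C[C@@H](Oc1c(O)cc(CC=C)cc1OC)C(=O)c1cc(OC)c(O[Si](C)(C)C(C)(C)C)c(OC)c1 | intermediate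
11 | (1S,2R)-2-(4-allyl-2-hydroxy-6-methoxyphenoxy)-1-[4-(tert-butyldimethylsilyloxy)-3,5-dimethoxyphenyl]propan-1-ol | C[C@@H](Oc1c(O)cc(CC=C)cc1OC)[C@@H](O)c1cc(OC)c(O[Si](C)(C)C(C)(C)C)c(OC)c1 | intermediate
12 | aryl pentafluorophenyl carbonate of 11 (acylated on the ring phenol, carbinol free) | C[C@@H](Oc1c(OC(=O)Oc2c(F)c(F)c(F)c(F)c2F)cc(CC=C)cc1OC)[C@@H](O)c1cc(OC)c(O[Si](C)(C)C(C)(C)C)c(OC)c1 | intermediate
13 | (4S,5R)-9-allyl-4-[4-(tert-butyldimethylsilyloxy)-3,5-dimethoxyphenyl]-7-methoxy-5-methyl-4,5-dihydro-2H-1,3,6-benzotrioxocin-2-one | C[C@H]1Oc2c(OC)cc(CC=C)cc2OC(=O)O[C@H]1c3cc(OC)c(O[Si](C)(C)C(C)(C)C)c(OC)c3 | intermediate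
14 | desilylated phenoxide of 13, eight-membered ring intact | C[C@H]1Oc2c(OC)cc(CC=C)cc2OC(=O)O[C@H]1c3cc(OC)c([O-])c(OC)c3 | intermediate
15 | (R)-configured p-quinone methide bearing the aryl hemicarbonate anion | C[C@@H](Oc1c(OC)cc(CC=C)cc1OC(=O)[O-])C=C1C=C(OC)C(=O)C(OC)=C1 | intermediate
16 | (R)-configured p-quinone methide bearing the free aryl oxide | C[C@@H](Oc1c(OC)cc(CC=C)cc1[O-])C=C1C=C(OC)C(=O)C(OC)=C1 | intermediate
17 | 4-[(2R,3R)-7-allyl-5-methoxy-3-methyl-2,3-dihydro-1,4-benzodioxin-2-yl]-2,6-dimethoxyphenol | C=CCc1cc(OC)c2c(c1)O[C@H](c1cc(OC)c(O)c(OC)c1)[C@@H](C)O2 | target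

Total step count: 7
Longest linear sequence: 7 steps (1 → 2 → 6 → 8 → 10 → 11 → 13 → 17)

Steps most likely to fail

Step 7.
- What may go wrong: adventitious water may capture the quinone methide. Loss of the C3 proton may tautomerise it to the enol ether and erode the stereocentre. The cis to trans equilibration may also stay incomplete.
- Fallback, using known chemistry: it sets out from diol 11. A catalytic Brønsted or Lewis acid (p-TsOH or BF3·OEt2, CH2Cl2, −20 °C) ionises the electron-rich benzylic alcohol. The neighbouring phenol closes on the cation under thermodynamic control to give the trans silyl-protected benzodioxane F1. Removal of the silyl group with TBAF in THF comes back to the route at 17.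

Step 6.
- What may go wrong: oligomerisation may replace eight-membered closure, or the benzylic carbonate may ionise prematurely during formation or handling.
- Fallback: it sets out from phenol ketone 10. The phenol is acylated with 4-nitrophenyl chloroformate and pyridine to give the mixed 4-nitrophenyl carbonate F2. The ketone is then reduced with Zn(BH4)2 in dilute ether. The metal alkoxide is thus born next to an already activated carbonyl and closes the ring by expelling 4-nitrophenoxide. This comes back to the route at 13.

Step 3.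
- What may go wrong: the doubly ortho-substituted phenol may couple sluggishly, and the basic Mitsunobu medium may partly racemise the α-keto stereocentre.
- Fallback: it sets out from hydroxy ketone 6. MsCl and Et3N at −20 °C convert it into the (S)-mesylate F3. The caesium phenoxide of 7 (Cs2CO3, MeCN, 0 °C) displaces the mesylate in a classical SN2 reaction with inversion, the method used for optically active aryloxypropionates. This comes back to the route at 8.

Further compounds
F1 | step 7 | tert-butyl{4-[(2R,3R)-7-allyl-5-methoxy-3-methyl-2,3-dihydro-1,4-benzodioxin-2-yl]-2,6-dimethoxyphenoxy}dimethylsilane | C=CCc1cc(OC)c2c(c1)O[C@H](c1cc(OC)c(O[Si](C)(C)C(C)(C)C)c(OC)c1)[C@@H](C)O2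
F2 | step 6 | 5-allyl-2-{[(R)-1-[4-(tert-butyldimethylsilyloxy)-3,5-dimethoxyphenyl]-1-oxopropan-2-yl]oxy}-3-methoxyphenyl 4-nitrophenyl carbonate | C[C@@H](Oc1c(OC(=O)Oc2ccc(cc2)[N+](=O)[O-])cc(CC=C)cc1OC)C(=O)c1cc(OC)c(O[Si](C)(C)C(C)(C)C)c(OC)c1
F3 | step 3 | (S)-1-[4-(tert-butyldimethylsilyloxy)-3,5-dimethoxyphenyl]-1-oxopropan-2-yl methanesulfonate | C[C@H](OS(C)(=O)=O)C(=O)c1cc(OC)c(O[Si](C)(C)C(C)(C)C)c(OC)c1
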